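Days were the unit of the meeting on the theta flask, whose chains rise and fall on that scale. The chair set out the charges, the readings and the question.

| flask | free monomer | transfer agent | initiator | remark | time |
|---|---|---|---|---|---|
| theta | 0.050 M | 0.015 M | 5.5 mol% | the very flask that is asked about, followed so far |  |
| epsilon | 0.050 M | 0.022 M | 5.5 mol% | run made earlier |  |
| flask | 0.050 M | 0.0150 M | 5.5 mol% |  | 15 d |

| theta: time / d | theta: monomer in chains / % | epsilon: time / d | epsilon: monomer in chains / % |
|---|---|---|---|
| 0.250 | 11.6 | 0.250 | 10.4 |
| 0.500 | 15.9 | 0.500 | 16.0 |
| 0.833 | 23.0 | 1.04 | 16.7 |
| 1.25 | 22.4 | 2.08 | 17.8 |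
| 2.00 | 21.2 | 4.00 | 9.0 |
| 4.00 | 15.5 | 8.00 | 3.0 |
| 6.00 | 9.5 | 15.0 | 1.3 |

(scatter of a reading: 1 percentage point)

- the moment within 15 d at which there is most monomer in chains
- the amount of monomer in chains, in percent of the free monomer charged, at that time



The kineticist argued that the curve has two regimes: at first the feed of monomer into chains outruns the loss, later the loss stands by itself, and the top is the crossing at which control changes hands. From 21.2% at 2.00 d to 9.5% at 6.00 d in the theta run she read 3.45 d, and this she named the decay half-life: the time in which monomer in chains halves once the feed is over, a first-order decay.

A colleague objected. The epsilon run, from 17.8% at 2.08 d to 3.0% at 8.00 d, gives 2.30 d. She answered that this last reading carries a scatter of 1 percentage point, so that figure is loose.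

My own reckoning, as writer of these minutes: the theta rise took 0.833 d, less time than the decay half-life, so I place the top between 0.833 d and 1.25 d. Running the half-life back from 2.00 d to 1.25 d gives 24.6%, and the top should stand under that line.

The forecast says the readings “form a broad top” and puts it at 1.1 d with 22.7%.

The flask gives 1.11 d and 23.7%, inside my interval and under my line.

    free monomer + initiator → living end + monomer in chains (k = 2.90 /M/h)
    free monomer + living end → monomer in chains + living end, rate k2*[living end]*[free monomer] (k = 27.0 /M/h)
    living end + transfer agent → dead chain (kL = 19.0 /M/h)
    monomer in chains → over-reaction product (k = 0.00870 /h)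

The step from living end and transfer agent to dead chain is the largest single effect on the top of the theta flask: with that step taken away, the highest amount is 73.4% instead of 23.7%, while with the initiator held level, which is a further part of it, it is 61.8%. Past the crossing the decay half-life carries the flask: from 23.0% at 1.50 d it gives 1.53% at 15.0 d, and the flask holds 1.42%. In the epsilon run the same half-life takes the reading of 9.0% at 4.00 d down to 0.987% at 15.0 d, and the reading there, with its scatter of 1 point, is 1.3%.

(All runs were computed with constants of no real substance; scatter was added.)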